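in all of them: electrophile 0.20 M

|  | nucleophile | free base | protic impurity | remark | time |
|---|---|---|---|---|---|
| noon | 0.24 M | 0.33 M | 4 mM | run made earlier |  |
| dawn | 0.24 M | 0.81 M | 4 mM | run made earlier |  |
| alpha | 0.240 M | 0.360 M | 4.00 mM |  | 2.5 h |
| eta | 0.240 M | 0.240 M | 4.00 mM |  | 2.5 h |
| beta | 0.240 M | 0.540 M | 4.00 mM |  | 2.5 h |

| run | time / h | electrophile / % | target / % |
|---|---|---|---|
| noon | 0.200 | 54.7 | 18.9 |
| noon | 0.667 | 24.1 | 33.6 |
| noon | 1.33 | 12.1 | 40.9 |
| noon | 2.00 | 6.6 | 45.0 |
| noon | 2.50 | 5.2 | 46.7 |
| dawn | 0.200 | 54.9 | 18.5 |
| dawn | 0.667 | 24.0 | 33.9 |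
| dawn | 1.33 | 11.4 | 42.5 |
| dawn | 2.00 | 6.3 | 46.9 |
| dawn | 2.50 | 4.0 | 48.6 |

(readings scatter by 0.3 percentage points)

- what was read earlier has a scatter of 0.3 percentage points, one standard deviation

* part of the electrophile that has reacted at the end, alpha
* part of the electrophile that has reacted at the end, eta
* part of the electrophile that has reacted at the end, beta
* what raising the concentration of free base from its lowest to its highest value here does to the part of the electrophile that has reacted (changes below 5 percentage points count as none) (it falls / no change / it rises)

At early times noon and dawn lay on one curve. Noon lost 45.3% of its electrophile in the first 0.200 h, and at that reading dawn kept 54.9% against noon's 54.7%. Then came the knee. Noon lost 31 percentage points in the next 0.467 h, and by 0.667 h its target, at 33.6%, stood above its electrophile, at 24.1%.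

The tail flattened, and there the runs parted slightly. At 2.50 h noon kept 5.2% electrophile and dawn 4.0%. That gap of 1.2 points compares with a scatter of 0.42 points on a difference. Dawn held 2.45 times noon's free base, so I reckoned 0.93 points per doubling. I call this the base leverage: the points of electrophile that a doubling of free base takes off the end reading, with time and the other charges held.

Eta lay below noon in free base, so there I stretched the reading. But noon's target at its last reading, 2.50 h, was 0.0934 M, less than eta's 0.240 M of free base. Reckoned at one free base per target, that left 0.147 M of eta's charge, so I expected no stall. From noon I reckoned 94.9% for alpha, 94.4% for eta and 95.5% for beta. The span of 1.1 points was under the 5 points mark, so I expected no change.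

The forecast gave 95.6%, 77% and 96%, with the trend: it rises. For eta it held that “base (0.236 M usable) runs out near 75–80% conversion and the reaction stalls”. There my reckoning differed.

The flask gave 95.1% for alpha, 94.9% for eta and 95.4% for beta. The trend was no change, with a change of 0.53 points.

    electrophile + nucleophile → acid set free + target (k = 0.00170 M⁻¹ s⁻¹)
    electrophile + protic impurity → quenched substrate (k = 0.0656 M⁻¹ s⁻¹)
    nucleophile + acid set free ⇌ protonated nucleophile, settled at all times (K = 4720 M⁻¹)
    2 electrophile → self-condensation product (k = 0.00161 M⁻¹ s⁻¹)
    acid set free → by-product carried off (k = 7.72 × 10⁻⁴ s⁻¹)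
    acid set free + free base ⇌ salt of the base, settled at all times (K = 780 M⁻¹)

In eta, 89% of the charged free base was still free at 2.50 h. Started from alpha's result, the base leverage gave 94.6% for eta, which stood at 94.9%. From the same start it gave 95.6% for beta, which stood at 95.4%.

(The runs were generated by integration from invented constants; noise was put on by code.)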